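Atoms are numbered in the order of the target SMILES: ring A = γ-lactone C8/C9/O12/C13/C15, ring B = cyclopentanone C6/C7/C8/C15/C17, ring C = δ-lactone C4/C5/C6/C19/O21/C22. Abbreviations: TBS = tert-butyldimethylsilyl, TMS = trimethylsilyl, pin = pinacolato.

## Analysis of the target

The compound is tricyclic: γ-lactone ring A is cis-fused to cyclopentanone ring B, and ring B is spiro-linked at C6 to δ-lactone ring C. It has five stereocentres (4S, 6R, 8R, 15R, 22S). H8 and the C15 methyl are cis. The lactone carbonyl C19 lies on the convex face of the A/B bicycle (the side of H8 and the C15 methyl) and C5 on the concave side. The isopropenyl group on C4 is cis to the isobutyryl group on C22. C6 and C15 are both quaternary and flank the ketone C17, so C17 belongs to two non-enolisable 1,3-dicarbonyl units (C13/C17 and C17/C19) that nucleophiles can cleave by retro-Claisen attack. C22–H sits between the C23 ketone and the lactone oxygen and can epimerise, and the 1,1-disubstituted alkene is sensitive to acids and electrophiles. The hard part is the spiro centre C6: a quaternary carbon between two carbonyl groups, next to a second quaternary centre, which neither a Michael nor an aldol reaction delivers directly. The strategy rests on reading C6 with C17 and C19 as a 2-acyl-2-alkylcyclopentanone, the product of a 1,2-acyl shift in a 2,3-epoxycyclohexanone in which C19 is still a ring carbon between C17 and C6.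

## Retrosynthetic reasoning

**Target 28 to lactol 27.** The last operation is an oxidation only: the lactol carbon C19 becomes the lactone carbonyl and the C23 carbinol becomes the ketone. Unveiling the C23 ketone last, under neutral conditions, means the epimerisable C22–H never sees acid or base while it is α to a carbonyl group.

**27 to keto aldehyde 25.** Cutting the O21–C19 bond gives a formyl group on C6 and a protected hydroxyl on C22. The forward step is desilylation; the free O21 hydroxyl closes onto the aldehyde by itself, and the lactol shields the non-enolisable β-keto aldehyde from deformylation.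

**25 to epoxy ketone 24 (key disconnection).** The C6–C17 bond of ring B is cut and C17 is reconnected to C19. This turns the spiro 1,3-dicarbonyl centre into a tertiary epoxide carbon of a six-membered ring, where it is easy to build. The forward reaction, a Lewis-acid 1,2-acyl shift, forms ring B and the C6 stereocentre in one stereospecific step.

**24 to enone 23.** Removing the epoxide oxygen gives a cyclohexenone with the alkene at C19=C6. The forward nucleophilic epoxidation must place oxygen on the convex face, because that face is copied into the spiro centre, and it must leave the isopropenyl group untouched.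

**23 to diketone 21.** The C19=C6 bond is cut by a retro-aldol condensation. C15 is quaternary, so the C17 ketone can enolise only toward C19, which makes the forward closure unambiguous on that side.

**21 to β-keto lactone 20.** The C15–methyl bond is cut. Forward, the methyl enters trans to the C8 side chain, which gives the cis ring fusion.

**20 to butenolide 4 and silyl enol ether 19.** The C7–C8 bond is cut. Acceptor 4 is doubly activated and chelating, so a chiral Lewis acid can set C8. Donor 19 is the kinetic enol ether of methyl ketone 18, and 4 comes from 1 and 2 by Knoevenagel condensation and lactonisation.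

**18 to 17 and 16.** These are protecting-group operations: the C6 ketone travels as a dioxolane and the two side-chain oxygens as silyl ethers. C23 is kept at the carbinol level so that the molecule never holds two ketals that must be told apart and never needs a hindered ketal removed next to C22.

**16 to aldehyde 7 and allylboronate 14.** The C4–C22 bond is cut. A closed allylboration transition state converts the E geometry of 14 into the required C4/C22 relationship and sets both centres at once. 7 comes from hydroxy ester 5 through 6.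

**14 to 13, 12, 11, then 9 and 10.** The trisubstituted E alkene is made by a stabilised Wittig reaction of aldehyde 9 (from ester 8) with ylide 10. Reduction, acetylation and borylation follow.

## Alternatives that were turned down

**Alternative 1:** Ring B is traced back to a cyclobutane. The C15–C17 and C7–C8 bonds would be formed by an enantioselective [2+2] photocycloaddition of A1 with A2, run with a chiral oxazaborolidine-type Lewis acid and light that only the complexed lactone absorbs, to give A3. A one-carbon ring expansion of the methylenecyclobutane would then give the cyclopentanone.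
- For it: both ring-fusion centres, including the quaternary C15, come from one catalytic step and two very simple compounds. On this point it is stronger than the chosen route, which sets C15 by a substrate-controlled methylation.
- Against it: A1 is a hindered, weakly absorbing lactone with a gem-dimethyl group next to the reacting carbon. The orientation of A2 must put the exocyclic methylene on C17. The ring expansion must move C7 and not the quaternary C15.
- Comparison: after all that, C6 is still a bare CH2. The spiro centre, C19 and the whole side chain would have to be added by two successive enolate reactions at one carbon. The chosen route brings C6 in already carrying C5 and C19, so its step count after ring B is lower.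

**Alternative 2:** The C6–C19 bond is cut. In A4 the C22 oxygen carries an imidazole-1-carbonyl group; a hindered potassium amide base would form the C17 enolate (possible only toward C6), and its attack on the tethered carbonyl would close ring C and give A5.
- For it: the spiro centre and ring C form in one step at the final oxidation level. O-acylation would need an eight-membered ring. The endgame is one deprotection, and no Lewis acid meets the isopropenyl group. On these points it is as strong as or stronger than the chosen route.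
- Against it: the face of attack is only the kinetic exo preference of a flat enolate whose tether can reach both faces. A4 itself needs the cis-fused keto lactone with the side chain already on C6, that is, alkylation of a hindered cyclopentanone enolate with a β-branched primary electrophile, after a separate synthesis of the A/B bicycle.
- Comparison: the chosen route offers convergence, since the side chain enters during ring construction, and a stereospecific transfer of configuration from an epoxide whose face is set on a rigid bicycle.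

**Alternative 3:** The C7–C8 bond is cut inside ring B. A chiral copper bis(oxazoline) Lewis acid would bind the two carbonyl oxygens of divinyl ketone A6 and trigger a conrotatory 4π closure. The β-silyl group would steer the cation to an exocyclic C6=C5 alkene, and protonation at C15 would give A7.
- For it: ring B and C8 come from one catalytic step on an achiral dienone, and the exocyclic enone is a handle for attaching C4. For making ring B alone it is shorter than the chosen Michael, aldol, epoxidation and shift sequence.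
- Against it: the new bond forms next to the gem-dimethyl carbon C9, which slows closure and erodes torquoselectivity. A7 is an α-methylene ketone prone to isomerise or polymerise, and C15 still needs its methyl.
- Comparison: C4 would have to be joined to C5 by conjugate addition of a secondary carbon nucleophile with no clear control of the C4 configuration, and C19 would then be added as in alternative 2. The chosen route sets C4 and C22 beforehand by allylboration and needs no such union.

Key step: step 17

Remark 1: C23 is carried as an (R)-configured silyl-protected carbinol and oxidised in the last step. Its configuration is not part of the target and is chosen so that the Felkin–Anh preference of aldehyde 7 and the catalyst of step 9 act in the same sense.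

Remark 2: the sense of induction assigned to (S)-TRIP (step 9) and to the (S,S)-tert-butyl-bis(oxazoline) ligand (step 13) follows the accepted models for simpler substrates; the antipodal catalyst is equally available if the first adduct shows the opposite sense.

Remark 3: 2-hydroxy-2-methylpropanal (2) is supplied as its dimer, which reverts to the monomer on heating.

## Route

Step 1
Reactants: 1 methyl acetoacetate; 2 2-hydroxy-2-methylpropanal
Product: 4 3-acetyl-5,5-dimethylfuran-2(5H)-one, via Knoevenagel adduct 3 (not isolated)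
Conditions: piperidine (10 mol %), AcOH (10 mol %), toluene, Dean–Stark, reflux
Reagents that add atoms: none
Why: Knoevenagel condensation of the non-enolisable aldehyde with the active methylene of 1; the tertiary hydroxyl of the (Z)-adduct then closes onto the methyl ester (lactonisation), and since the E and Z adducts interconvert all material should funnel to the butenolide.

Step 2
Reactants: 5 methyl (2R)-2-hydroxy-3-methylbutanoate
Product: 6 methyl (2R)-2-(TBSO)-3-methylbutanoate
Conditions: TBSCl, imidazole, DMF, rt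
Reagents that add atoms: tert-butyldimethylsilyl chloride, CC(C)(C)[Si](C)(C)Cl
Why: standard silylation of a secondary α-hydroxy ester; the stereocentre is not touched.

Step 3
Reactants: 6 methyl (2R)-2-(TBSO)-3-methylbutanoate
Product: 7 (2R)-2-(TBSO)-3-methylbutanal
Conditions: i-Bu2AlH (1.1 equiv), CH2Cl2, −78 °C; aq. Rochelle salt
Reagents that add atoms: none
Why: half-reduction of an α-silyloxy ester; the aluminium hemiacetal is stable at −78 °C and releases the aldehyde only on work-up, and the aldehyde is used at once to avoid α-epimerisation.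

Step 4
Reactants: 8 ethyl 2-(2-methyl-1,3-dioxolan-2-yl)acetate
Product: 9 2-(2-methyl-1,3-dioxolan-2-yl)acetaldehyde
Conditions: i-Bu2AlH (1.05 equiv), CH2Cl2, −78 °C; aq. Rochelle salt
Reagents that add atoms: none
Why: the same low-temperature ester half-reduction; the β-ketal aldehyde is taken on crude.

Step 5
Reactants: 9 2-(2-methyl-1,3-dioxolan-2-yl)acetaldehyde; 10 ethyl 2-(triphenyl-λ5-phosphanylidene)propanoate
Product: 11 ethyl (2E)-2-methyl-4-(2-methyl-1,3-dioxolan-2-yl)but-2-enoate
Conditions: CH2Cl2, rt
Reagents that add atoms: none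
Why: Wittig olefination with a stabilised α-methyl ylide, which should give the E trisubstituted enoate with high selectivity.

Step 6
Reactants: 11 ethyl (2E)-2-methyl-4-(2-methyl-1,3-dioxolan-2-yl)but-2-enoate
Product: 12 (2E)-2-methyl-4-(2-methyl-1,3-dioxolan-2-yl)but-2-en-1-ol
Conditions: i-Bu2AlH (2.2 equiv), CH2Cl2, −78 to 0 °C
Reagents that add atoms: none
Why: 1,2-reduction of the enoate to the allylic alcohol with retention of alkene geometry.

Step 7
Reactants: 12 (2E)-2-methyl-4-(2-methyl-1,3-dioxolan-2-yl)but-2-en-1-ol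
Product: 13 (2E)-2-methyl-4-(2-methyl-1,3-dioxolan-2-yl)but-2-en-1-yl acetate
Conditions: Ac2O, pyridine, DMAP (cat.), CH2Cl2, 0 °C to rt
Reagents that add atoms: acetic anhydride, CC(=O)OC(C)=O
Why: acetylation installs the leaving group for π-allylpalladium formation.

Step 8
Reactants: 13 (2E)-2-methyl-4-(2-methyl-1,3-dioxolan-2-yl)but-2-en-1-yl acetate
Product: 14 4,4,5,5-tetramethyl-2-[(2E)-2-methyl-4-(2-methyl-1,3-dioxolan-2-yl)but-2-en-1-yl]-1,3,2-dioxaborolane
Conditions: B2pin2 (1.1 equiv), Pd2(dba)3 (2.5 mol %, zerovalent palladium), DMSO, 50 °C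
Reagents that add atoms: bis(pinacolato)diboron, CC1(C)OB(OC1(C)C)B1OC(C)(C)C(C)(C)O1
Why: Miyaura-type borylation of an allylic acetate; oxidative addition gives the syn π-allylpalladium acetate, and transmetallation with B2pin2 followed by reductive elimination places boron on the less hindered CH2 terminus, so the E geometry should be carried through.

Step 9
Reactants: 7 (2R)-2-(TBSO)-3-methylbutanal; 14 4,4,5,5-tetramethyl-2-[(2E)-2-methyl-4-(2-methyl-1,3-dioxolan-2-yl)but-2-en-1-yl]-1,3,2-dioxaborolane
Product: 16 (3R,4S,5S)-3-(TBSO)-2,6-dimethyl-5-[(2-methyl-1,3-dioxolan-2-yl)methyl]hept-6-en-4-ol, via pinacol borate 15 (not isolated)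
Conditions: (S)-TRIP [(S)-3,3'-bis(2,4,6-triisopropylphenyl)-1,1'-binaphthyl-2,2'-diyl hydrogen phosphate] (5 mol %), 4 Å MS, toluene, −30 °C to rt; aq. NaHCO3
Reagents that add atoms: none
Why: chiral phosphoric acid-catalysed allylboration through a closed chair transition state; the E geometry of 14 gives the anti relationship between the C22 hydroxyl and the C5 branch (4S with 22S), and the acid directs addition to the Si face of the aldehyde, which is also the Felkin–Anh face of the (R)-α-silyloxy aldehyde, so catalyst and substrate should reinforce each other.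

Step 10
Reactants: 16 (3R,4S,5S)-3-(TBSO)-2,6-dimethyl-5-[(2-methyl-1,3-dioxolan-2-yl)methyl]hept-6-en-4-ol
Product: 17 2-[(2S,3S,4R)-3,4-bis(TBSO)-5-methyl-2-(prop-1-en-2-yl)hexyl]-2-methyl-1,3-dioxolane
Conditions: TBSOTf, 2,6-lutidine, CH2Cl2, −78 to 0 °C
Reagents that add atoms: tert-butyldimethylsilyl trifluoromethanesulfonate, CC(C)(C)[Si](C)(C)OS(=O)(=O)C(F)(F)F
Why: silylation of a hindered secondary alcohol with the silyl triflate; the ketone ketal should survive at low temperature.

Step 11
Reactants: 17 2-[(2S,3S,4R)-3,4-bis(TBSO)-5-methyl-2-(prop-1-en-2-yl)hexyl]-2-methyl-1,3-dioxolane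
Product: 18 (4S,5S,6R)-5,6-bis(TBSO)-7-methyl-4-(prop-1-en-2-yl)octan-2-one
Conditions: p-TsOH·H2O (10 mol %), THF/H2O (5:1), rt
Reagents that add atoms: water, O
Why: acid-catalysed hydrolysis of the only ketal in the molecule; hindered secondary silyl ethers and the isopropenyl group tolerate catalytic sulfonic acid in wet THF at room temperature.

Step 12
Reactants: 18 (4S,5S,6R)-5,6-bis(TBSO)-7-methyl-4-(prop-1-en-2-yl)octan-2-one
Product: 19 (4S,5S,6R)-5,6-bis(TBSO)-7-methyl-4-(prop-1-en-2-yl)-2-(TMSO)oct-1-ene
Conditions: LiN(i-Pr)2 (1.1 equiv), Me3SiCl (in situ), THF, −78 °C; non-aqueous work-up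
Reagents that add atoms: chlorotrimethylsilane, C[Si](C)(C)Cl
Why: kinetic deprotonation of the methyl ketone at CH3 (C7) rather than at the β-branched CH2 (C5), trapped in situ, should give the terminal silyl enol ether.

Step 13
Reactants: 4 3-acetyl-5,5-dimethylfuran-2(5H)-one; 19 (4S,5S,6R)-5,6-bis(TBSO)-7-methyl-4-(prop-1-en-2-yl)-2-(TMSO)oct-1-ene
Product: 20 (4R)-3-acetyl-4-[(4S,5S,6R)-5,6-bis(TBSO)-7-methyl-2-oxo-4-(prop-1-en-2-yl)octyl]-5,5-dimethyloxolan-2-one (C3 epimers and enol form)
Conditions: Cu(OTf)2 (10 mol %), (S,S)-t-Bu-box [2,2'-(propane-2,2-diyl)bis((4S)-4-tert-butyl-4,5-dihydro-1,3-oxazole)] (11 mol %), (CF3)2CHOH (1.5 equiv), CH2Cl2, −78 to −40 °C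
Reagents that add atoms: none
Why: enantioselective Mukaiyama–Michael addition; the divalent copper bis(oxazoline) complex chelates the lactone and acetyl carbonyls of 4 in a square-planar complex, one tert-butyl group shields the Si face of C8 and the enol ether adds to the Re face (8R), while the fluorinated alcohol takes over the silyl group and turns the catalyst over; C15 stays a mixture that the next step erases.

Step 14
Reactants: 20 (4R)-3-acetyl-4-[(4S,5S,6R)-5,6-bis(TBSO)-7-methyl-2-oxo-4-(prop-1-en-2-yl)octyl]-5,5-dimethyloxolan-2-one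
Product: 21 (3R,4R)-3-acetyl-4-[(4S,5S,6R)-5,6-bis(TBSO)-7-methyl-2-oxo-4-(prop-1-en-2-yl)octyl]-3,5,5-trimethyloxolan-2-one
Conditions: MeI, K2CO3, acetone, rt
Reagents that add atoms: iodomethane, CI
Why: C-alkylation of the β-keto lactone enolate; methyl iodide approaches anti to the C8 side chain, so the methyl ends cis to H8 and the acetyl cis to the C7 chain (15R), as the cis ring fusion requires.

Step 15
Reactants: 21 (3R,4R)-3-acetyl-4-[(4S,5S,6R)-5,6-bis(TBSO)-7-methyl-2-oxo-4-(prop-1-en-2-yl)octyl]-3,5,5-trimethyloxolan-2-one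
Product: 23 (3aR,7aR)-5-[(2S,3S,4R)-3,4-bis(TBSO)-5-methyl-2-(prop-1-en-2-yl)hexyl]-3,3,7a-trimethyl-3a,4-dihydro-2-benzofuran-1,7(3H,7aH)-dione, via ketol 22 (not isolated)
Conditions: t-BuOK (0.3 equiv), t-BuOH/THF, 4 Å MS, 0 °C to rt
Reagents that add atoms: none
Why: intramolecular aldol condensation of a 1,5-diketone (second half of a Robinson annulation, 6-enolendo-exo-trig); the acetyl methyl C19 adds to the unhindered C6 ketone and the ketol loses water by E1cB, while the opposite closure (C5 onto C17) would join a tertiary and a quaternary carbon next to C15 and should be disfavoured.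

Step 16
Reactants: 23 (3aR,7aR)-5-[(2S,3S,4R)-3,4-bis(TBSO)-5-methyl-2-(prop-1-en-2-yl)hexyl]-3,3,7a-trimethyl-3a,4-dihydro-2-benzofuran-1,7(3H,7aH)-dione
Product: 24 (3aR,5R,6R,7aR)-5-[(2S,3S,4R)-3,4-bis(TBSO)-5-methyl-2-(prop-1-en-2-yl)hexyl]-5,6-epoxy-3,3,7a-trimethylhexahydro-2-benzofuran-1,7-dione
Conditions: t-BuOOH (anhydrous, 3 equiv), DBU (1.5 equiv), CH2Cl2, 0 °C to rt
Reagents that add atoms: tert-butyl hydroperoxide, CC(C)(C)OO
Why: Weitz–Scheffer nucleophilic epoxidation; the peroxide anion adds to C6 from the convex face of the cis-fused bicycle (the side of the C15 methyl and H8, away from ring A and its gem-dimethyl carbon C9) and the enolate closes onto oxygen on the same face, and a nucleophilic oxidant leaves the isopropenyl group alone.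

Step 17
Reactants: 24 (3aR,5R,6R,7aR)-5-[(2S,3S,4R)-3,4-bis(TBSO)-5-methyl-2-(prop-1-en-2-yl)hexyl]-5,6-epoxy-3,3,7a-trimethylhexahydro-2-benzofuran-1,7-dione
Product: 25 (3aR,5S,6aR)-5-[(2S,3S,4R)-3,4-bis(TBSO)-5-methyl-2-(prop-1-en-2-yl)hexyl]-3,3,6a-trimethyl-1,6-dioxohexahydro-1H-cyclopenta[c]furan-5-carbaldehyde
Conditions: BF3·OEt2 (1.1 equiv), CH2Cl2, −78 to −40 °C, 15 min; Et3N then aq. NaHCO3 at −78 °C
Reagents that add atoms: none
Why: BF3 binds the epoxide oxygen and the C6–O bond lengthens, because C6 is tertiary whereas positive charge at C19 would sit next to the C17 carbonyl. As that bond breaks, the acyl carbon C17 shifts from C19 to C6 on the face opposite the departing oxygen, which contracts the six-membered ring to ring B and leaves C19, still bonded to the oxygen, as a formyl group. The closest known reaction is the Lewis-acid rearrangement of 2,3-epoxy-3-alkylcyclohexanones (the isophorone oxide type) to 2-formyl-2-alkylcyclopentanones. Ring B thus closes by a 1,2-shift, a backside displacement at C6 through a three-centre transition state, not by an end-on cyclisation. The only new stereocentre, C6, is fixed by the epoxide: inversion at C6 places C19 on the convex face and C5 on the concave face (5S in 25 by CIP, the same spatial arrangement as 6R in the target). The step needs acyl rather than hydride migration, which the precedent supports, and C6–O rather than C19–O cleavage, which the tertiary centre secures. It must also spare the isopropenyl group and the silyl ether oxygens; low temperature, about one equivalent of Lewis acid and a cold amine quench are meant to limit capture of the boron-bound aldehyde, and the bulky silyl groups make O21 a poor internal nucleophile.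

Step 18
Reactants: 25 (3aR,5S,6aR)-5-[(2S,3S,4R)-3,4-bis(TBSO)-5-methyl-2-(prop-1-en-2-yl)hexyl]-3,3,6a-trimethyl-1,6-dioxohexahydro-1H-cyclopenta[c]furan-5-carbaldehyde
Product: 27 (3aR,5S,5'S,6'S,6aR)-2'-hydroxy-6'-[(1R)-1-hydroxy-2-methylpropyl]-3,3,6a-trimethyl-5'-(prop-1-en-2-yl)tetrahydro-1H-spiro[cyclopenta[c]furan-5,3'-oxane]-1,6(6aH)-dione (both C2' anomers), via dihydroxy aldehyde 26 (not isolated)
Conditions: HF·pyridine, pyridine, THF, 0 °C to rt
Reagents that add atoms: none
Why: buffered fluoride cleavage of both silyl ethers; once O21 is free the hydroxy aldehyde closes to the six-membered lactol (6-exo-trig addition to the formyl group), which protects the non-enolisable β-keto aldehyde from deformylation.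

Step 19
Reactants: 27 (3aR,5S,5'S,6'S,6aR)-2'-hydroxy-6'-[(1R)-1-hydroxy-2-methylpropyl]-3,3,6a-trimethyl-5'-(prop-1-en-2-yl)tetrahydro-1H-spiro[cyclopenta[c]furan-5,3'-oxane]-1,6(6aH)-dione
Product: 28 (3aR,5R,5'S,6'S,6aR)-3,3,6a-trimethyl-6'-(2-methylpropanoyl)-5'-(prop-1-en-2-yl)tetrahydro-1H-spiro[cyclopenta[c]furan-5,3'-oxane]-1,2',6(6aH)-trione (CNP0216954.2)
Conditions: Dess–Martin periodinane (3 equiv), pyridine, CH2Cl2, rt
Reagents that add atoms: none
Why: Dess–Martin oxidation of the lactol to the δ-lactone and of the hindered C23 carbinol to the ketone in one operation; the conditions are buffered and neutral, so C22 should not epimerise, and the temporary C23 stereocentre disappears.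

## Compound list

1 | methyl acetoacetate | COC(=O)CC(C)=O | starting material
2 | 2-hydroxy-2-methylpropanal | CC(C)(O)C=O | starting material
3 | methyl (2Z)-2-acetyl-4-hydroxy-4-methylpent-2-enoate | COC(=O)/C(C(C)=O)=C\C(C)(C)O | intermediate (not isolated)
4 | 3-acetyl-5,5-dimethylfuran-2(5H)-one | CC(=O)C1=CC(C)(C)OC1=O | intermediate
5 | methyl (2R)-2-hydroxy-3-methylbutanoate | COC(=O)[C@H](O)C(C)C | starting material
6 | methyl (2R)-2-(TBSO)-3-methylbutanoate | COC(=O)[C@H](O[Si](C)(C)C(C)(C)C)C(C)C | intermediate
7 | (2R)-2-(TBSO)-3-methylbutanal | O=C[C@H](O[Si](C)(C)C(C)(C)C)C(C)C | intermediate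
8 | ethyl 2-(2-methyl-1,3-dioxolan-2-yl)acetate | CCOC(=O)CC1(C)OCCO1 | starting material
9 | 2-(2-methyl-1,3-dioxolan-2-yl)acetaldehyde | O=CCC1(C)OCCO1 | intermediate
10 | ethyl 2-(triphenyl-λ5-phosphanylidene)propanoate | CCOC(=O)C(C)=P(c1ccccc1)(c1ccccc1)c1ccccc1 | starting material
11 | ethyl (2E)-2-methyl-4-(2-methyl-1,3-dioxolan-2-yl)but-2-enoate | CCOC(=O)/C(C)=C/CC1(C)OCCO1 | intermediate
12 | (2E)-2-methyl-4-(2-methyl-1,3-dioxolan-2-yl)but-2-en-1-ol | OC/C(C)=C/CC1(C)OCCO1 | intermediate
13 | (2E)-2-methyl-4-(2-methyl-1,3-dioxolan-2-yl)but-2-en-1-yl acetate | CC(=O)OC/C(C)=C/CC1(C)OCCO1 | intermediate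
14 | 4,4,5,5-tetramethyl-2-[(2E)-2-methyl-4-(2-methyl-1,3-dioxolan-2-yl)but-2-en-1-yl]-1,3,2-dioxaborolane | CC1(C)OB(C/C(C)=C/CC2(C)OCCO2)OC1(C)C | intermediate
15 | 2-{[(3R,4S,5S)-3-(TBSO)-2,6-dimethyl-5-[(2-methyl-1,3-dioxolan-2-yl)methyl]hept-6-en-4-yl]oxy}-4,4,5,5-tetramethyl-1,3,2-dioxaborolane | C=C(C)[C@@H]([C@H](OB1OC(C)(C)C(C)(C)O1)[C@H](O[Si](C)(C)C(C)(C)C)C(C)C)CC2(C)OCCO2 | intermediate (not isolated)
16 | (3R,4S,5S)-3-(TBSO)-2,6-dimethyl-5-[(2-methyl-1,3-dioxolan-2-yl)methyl]hept-6-en-4-ol | C=C(C)[C@@H]([C@H](O)[C@H](O[Si](C)(C)C(C)(C)C)C(C)C)CC1(C)OCCO1 | intermediate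
17 | 2-[(2S,3S,4R)-3,4-bis(TBSO)-5-methyl-2-(prop-1-en-2-yl)hexyl]-2-methyl-1,3-dioxolane | C=C(C)[C@@H]([C@H](O[Si](C)(C)C(C)(C)C)[C@H](O[Si](C)(C)C(C)(C)C)C(C)C)CC1(C)OCCO1 | intermediate
18 | (4S,5S,6R)-5,6-bis(TBSO)-7-methyl-4-(prop-1-en-2-yl)octan-2-one | C=C(C)[C@@H]([C@H](O[Si](C)(C)C(C)(C)C)[C@H](O[Si](C)(C)C(C)(C)C)C(C)C)CC(C)=O | intermediate
19 | (4S,5S,6R)-5,6-bis(TBSO)-7-methyl-4-(prop-1-en-2-yl)-2-(TMSO)oct-1-ene | C=C(C)[C@@H]([C@H](O[Si](C)(C)C(C)(C)C)[C@H](O[Si](C)(C)C(C)(C)C)C(C)C)CC(=C)O[Si](C)(C)C | intermediate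
20 | (4R)-3-acetyl-4-[(4S,5S,6R)-5,6-bis(TBSO)-7-methyl-2-oxo-4-(prop-1-en-2-yl)octyl]-5,5-dimethyloxolan-2-one (C3 epimers) | C=C(C)[C@@H]([C@H](O[Si](C)(C)C(C)(C)C)[C@H](O[Si](C)(C)C(C)(C)C)C(C)C)CC(=O)C[C@@H]1C(C(C)=O)C(=O)OC1(C)C | intermediate
21 | (3R,4R)-3-acetyl-4-[(4S,5S,6R)-5,6-bis(TBSO)-7-methyl-2-oxo-4-(prop-1-en-2-yl)octyl]-3,5,5-trimethyloxolan-2-one | C=C(C)[C@@H]([C@H](O[Si](C)(C)C(C)(C)C)[C@H](O[Si](C)(C)C(C)(C)C)C(C)C)CC(=O)C[C@@H]1[C@](C)(C(C)=O)C(=O)OC1(C)C | intermediate
22 | (3aR,7aR)-5-[(2S,3S,4R)-3,4-bis(TBSO)-5-methyl-2-(prop-1-en-2-yl)hexyl]-5-hydroxy-3,3,7a-trimethylhexahydro-2-benzofuran-1,7-dione (C5 epimers) | C=C(C)[C@@H]([C@H](O[Si](C)(C)C(C)(C)C)[C@H](O[Si](C)(C)C(C)(C)C)C(C)C)CC1(O)CC(=O)[C@]2(C)C(=O)OC(C)(C)[C@@H]2C1 | intermediate (not isolated)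
23 | (3aR,7aR)-5-[(2S,3S,4R)-3,4-bis(TBSO)-5-methyl-2-(prop-1-en-2-yl)hexyl]-3,3,7a-trimethyl-3a,4-dihydro-2-benzofuran-1,7(3H,7aH)-dione | C=C(C)[C@@H]([C@H](O[Si](C)(C)C(C)(C)C)[C@H](O[Si](C)(C)C(C)(C)C)C(C)C)CC1=CC(=O)[C@]2(C)C(=O)OC(C)(C)[C@@H]2C1 | intermediate
24 | (3aR,5R,6R,7aR)-5-[(2S,3S,4R)-3,4-bis(TBSO)-5-methyl-2-(prop-1-en-2-yl)hexyl]-5,6-epoxy-3,3,7a-trimethylhexahydro-2-benzofuran-1,7-dione | C=C(C)[C@@H]([C@H](O[Si](C)(C)C(C)(C)C)[C@H](O[Si](C)(C)C(C)(C)C)C(C)C)C[C@]12O[C@H]1C(=O)[C@]3(C)C(=O)OC(C)(C)[C@@H]3C2 | intermediate (key-step precursor)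
25 | (3aR,5S,6aR)-5-[(2S,3S,4R)-3,4-bis(TBSO)-5-methyl-2-(prop-1-en-2-yl)hexyl]-3,3,6a-trimethyl-1,6-dioxohexahydro-1H-cyclopenta[c]furan-5-carbaldehyde | C=C(C)[C@@H]([C@H](O[Si](C)(C)C(C)(C)C)[C@H](O[Si](C)(C)C(C)(C)C)C(C)C)C[C@]2(C[C@H]3C(C)(C)OC(=O)[C@@]3(C)C2=O)C=O | intermediate (key-step product)
26 | (3aR,5S,6aR)-5-[(2S,3S,4R)-3,4-dihydroxy-5-methyl-2-(prop-1-en-2-yl)hexyl]-3,3,6a-trimethyl-1,6-dioxohexahydro-1H-cyclopenta[c]furan-5-carbaldehyde | C=C(C)[C@@H]([C@H](O)[C@H](O)C(C)C)C[C@]2(C[C@H]3C(C)(C)OC(=O)[C@@]3(C)C2=O)C=O | intermediate (not isolated)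
27 | (3aR,5S,5'S,6'S,6aR)-2'-hydroxy-6'-[(1R)-1-hydroxy-2-methylpropyl]-3,3,6a-trimethyl-5'-(prop-1-en-2-yl)tetrahydro-1H-spiro[cyclopenta[c]furan-5,3'-oxane]-1,6(6aH)-dione (C2' anomers) | C=C(C)[C@@H]1C[C@]2(C[C@H]3C(C)(C)OC(=O)[C@@]3(C)C2=O)C(O)O[C@@H]1[C@H](O)C(C)C | intermediate
28 | (3aR,5R,5'S,6'S,6aR)-3,3,6a-trimethyl-6'-(2-methylpropanoyl)-5'-(prop-1-en-2-yl)tetrahydro-1H-spiro[cyclopenta[c]furan-5,3'-oxane]-1,2',6(6aH)-trione | C=C(C)[C@@H]1C[C@]2(C[C@H]3C(C)(C)OC(=O)[C@@]3(C)C2=O)C(=O)O[C@@H]1C(=O)C(C)C | target

## Step count and least certain steps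

Total: 19 steps. Longest linear sequence: 16 steps (8 to 28, steps 4 to 19).

**Step 17 (key step).** The most likely failure is capture of the boron-bound aldehyde by the isopropenyl group: C1 can reach C19 through a six-membered transition state (carbonyl-ene or Prins closure). The aldehyde is non-enolisable, strongly activated and held near the alkene. Lesser risks are attack of the O21 ether oxygen on C6 (five-membered ring opening of the epoxide), hydride instead of acyl migration to give a 1,2-diketone, and an epoxide on the wrong face from step 16, which would invert C6. Fallback: the alkene is masked during the Lewis-acid step. Epoxy ketone 24 is treated with pyridinium tribromide and pyridine in CH2Cl2 at −78 °C to give the vicinal dibromide of 24, F1. BF3·OEt2 then gives the dibromo keto aldehyde F2. Zinc dust in AcOH/THF at 0 °C regenerates the isopropenyl group and returns to 25.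

**Step 9 (with step 8).** The likely failure is poor facial selectivity on the hindered α-silyloxy aldehyde, or partial loss of E geometry in the π-allylpalladium borylation, which would appear as the C4 epimer. Fallback: allylic alcohol 12 is converted with CBr4/PPh3 into (2E)-1-bromo-2-methyl-4-(2-methyl-1,3-dioxolan-2-yl)but-2-ene, F3. F3 is added to aldehyde 7 with CrCl2 (divalent chromium) in THF (Nozaki–Hiyama allylation). The allylchromium reagent equilibrates and gives the anti adduct regardless of bromide geometry, with Felkin–Anh control from 7, and returns to 16.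

**Step 13.** The likely failure is low facial selectivity or slow addition, because the β-carbon C8 of 4 is next to the gem-dimethyl carbon and the nucleophile is large. Fallback: stoichiometric auxiliary control. Ketone 18 is condensed with (S)-1-amino-2-(methoxymethyl)pyrrolidine to the hydrazone of 18, F4. F4 is deprotonated with LiN(i-Pr)2 at −78 °C and added to 4, giving the hydrazone Michael adduct F5 (azaenolate Michael addition). Two-phase aqueous oxalic acid cleaves the hydrazone and returns to 20; the antipodal hydrazine is used if the sense is opposite.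

**Step 15.** The likely failure is base-induced retro-Michael opening: the C7 enolate can expel the stabilised C15 carbanion, and re-closure would scramble C8 and C15. Closure in the wrong direction (C5 onto C17) is a lesser risk. Fallback: a directed, non-basic aldol. Diketone 21 is deprotonated kinetically at the acetyl methyl (LiN(i-Pr)2, Me3SiCl, −78 °C) to the C19 silyl enol ether of 21, F6. Catalytic Me3SiOTf in CH2Cl2 at −78 °C effects the intramolecular Mukaiyama aldol with silyl transfer to give the silyl ether of ketol 22, F7. This cannot undergo retro-aldol; DBU then eliminates silanol by E1cB and returns to 23.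

**Step 18.** The likely failure is acetalisation: under acidic fluoride the lactol and the free C23 hydroxyl can close to a bicyclic acetal that cannot be oxidised. Slow cleavage of the two hindered silyl ethers also leaves the keto aldehyde exposed to deformylation. Fallback: the aldehyde is oxidised first. Keto aldehyde 25 is treated with NaClO2, NaH2PO4 and 2-methylbut-2-ene in t-BuOH/H2O to give the β-keto acid F8, kept cold. HF·pyridine removes both silyl groups and the δ-hydroxy acid lactonises to the hydroxy lactone F9. Dess–Martin oxidation of the C23 carbinol returns to 28.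

## Further compounds

F1 | step 17 | (3aR,5S,6R,7aR)-5-[(2R,3S,4R)-3,4-bis(TBSO)-2-(1,2-dibromopropan-2-yl)-5-methylhexyl]-5,6-epoxy-3,3,7a-trimethylhexahydro-2-benzofuran-1,7-dione (epimers at the CBr carbon) | BrCC(C)(Br)[C@@H]([C@H](O[Si](C)(C)C(C)(C)C)[C@H](O[Si](C)(C)C(C)(C)C)C(C)C)C[C@]12O[C@H]1C(=O)[C@]3(C)C(=O)OC(C)(C)[C@@H]3C2
F2 | step 17 | (3aR,5R,6aR)-5-[(2R,3S,4R)-3,4-bis(TBSO)-2-(1,2-dibromopropan-2-yl)-5-methylhexyl]-3,3,6a-trimethyl-1,6-dioxohexahydro-1H-cyclopenta[c]furan-5-carbaldehyde (epimers at the CBr carbon) | BrCC(C)(Br)[C@@H]([C@H](O[Si](C)(C)C(C)(C)C)[C@H](O[Si](C)(C)C(C)(C)C)C(C)C)C[C@]2(C[C@H]3C(C)(C)OC(=O)[C@@]3(C)C2=O)C=O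
F3 | step 9 | 2-[(2E)-4-bromo-3-methylbut-2-en-1-yl]-2-methyl-1,3-dioxolane | BrC/C(C)=C/CC1(C)OCCO1
F4 | step 13 | (S)-1-amino-2-(methoxymethyl)pyrrolidine hydrazone of ketone 18 | C=C(C)[C@@H]([C@H](O[Si](C)(C)C(C)(C)C)[C@H](O[Si](C)(C)C(C)(C)C)C(C)C)CC(C)=NN1CCC[C@H]1COC
F5 | step 13 | (S)-1-amino-2-(methoxymethyl)pyrrolidine hydrazone of Michael adduct 20 (C3 epimers) | C=C(C)[C@@H]([C@H](O[Si](C)(C)C(C)(C)C)[C@H](O[Si](C)(C)C(C)(C)C)C(C)C)CC(C[C@@H]1C(C(C)=O)C(=O)OC1(C)C)=NN2CCC[C@H]2COC
F6 | step 15 | (3R,4R)-4-[(4S,5S,6R)-5,6-bis(TBSO)-7-methyl-2-oxo-4-(prop-1-en-2-yl)octyl]-3,5,5-trimethyl-3-[1-(TMSO)ethenyl]oxolan-2-one | C=C(C)[C@@H]([C@H](O[Si](C)(C)C(C)(C)C)[C@H](O[Si](C)(C)C(C)(C)C)C(C)C)CC(=O)C[C@@H]1[C@](C)(C(=C)O[Si](C)(C)C)C(=O)OC1(C)C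
F7 | step 15 | (3aR,7aR)-5-[(2S,3S,4R)-3,4-bis(TBSO)-5-methyl-2-(prop-1-en-2-yl)hexyl]-3,3,7a-trimethyl-5-(TMSO)hexahydro-2-benzofuran-1,7-dione (C5 epimers) | C=C(C)[C@@H]([C@H](O[Si](C)(C)C(C)(C)C)[C@H](O[Si](C)(C)C(C)(C)C)C(C)C)CC1(O[Si](C)(C)C)CC(=O)[C@]2(C)C(=O)OC(C)(C)[C@@H]2C1
F8 | step 18 | 5-[(2S,3S,4R)-3,4-bis(TBSO)-5-methyl-2-(prop-1-en-2-yl)hexyl]-3,3,6a-trimethyl-1,6-dioxohexahydro-1H-cyclopenta[c]furan-5-carboxylic acid (configuration as in 25) | C=C(C)[C@@H]([C@H](O[Si](C)(C)C(C)(C)C)[C@H](O[Si](C)(C)C(C)(C)C)C(C)C)C[C@]2(C[C@H]3C(C)(C)OC(=O)[C@@]3(C)C2=O)C(=O)O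
F9 | step 18 | (3aR,5R,5'S,6'S,6aR)-6'-[(1R)-1-hydroxy-2-methylpropyl]-3,3,6a-trimethyl-5'-(prop-1-en-2-yl)tetrahydro-1H-spiro[cyclopenta[c]furan-5,3'-oxane]-1,2',6(6aH)-trione | C=C(C)[C@@H]1C[C@]2(C[C@H]3C(C)(C)OC(=O)[C@@]3(C)C2=O)C(=O)O[C@@H]1[C@H](O)C(C)C
A1 | alternative 1 | 3,5,5-trimethylfuran-2(5H)-one | CC1=CC(C)(C)OC1=O
A2 | alternative 1 | propa-1,2-diene | C=C=C
A3 | alternative 1 | (1R,5R)-1,4,4-trimethyl-7-methylidene-3-oxabicyclo[3.2.0]heptan-2-one | C1[C@H]2C(C)(C)OC(=O)[C@@]2(C)C1=C
A4 | alternative 2 | imidazole-1-carboxylate of the C22 alcohol on the cis-fused keto lactone carrying the side chain at C6 (C6 epimers, C23 as dioxolane) | C=C(C)[C@@H]([C@H](OC(=O)n1ccnc1)C2(OCCO2)C(C)C)CC3C[C@H]4C(C)(C)OC(=O)[C@@]4(C)C3=O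
A5 | alternative 2 | target with C23 as its 1,3-dioxolane | C=C(C)[C@@H]1C[C@]2(C[C@H]3C(C)(C)OC(=O)[C@@]3(C)C2=O)C(=O)O[C@@H]1C4(OCCO4)C(C)C
A6 | alternative 3 | 5,5-dimethyl-3-{2-[(trimethylsilyl)methyl]prop-2-enoyl}furan-2(5H)-one | C=C(C[Si](C)(C)C)C(=O)C1=CC(C)(C)OC1=O
A7 | alternative 3 | (3aR,6aR)-3,3-dimethyl-5-methylidenetetrahydro-1H-cyclopenta[c]furan-1,6(6aH)-dione | C=C1C[C@H]2C(C)(C)OC(=O)[C@H]2C1=O
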